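**Retrosynthetic overview**
1. Numbering: carbocycle C1–C10 (C4 bears C15O2Me, C10 bears C14H3); the ether O bridges C5 and C10; lactone = O–C6, C7–C11(=C13H2)–C12(=O). Ring A = O, C5, C4, C3, C2, C1, C10; ring B = O, C5, C6, C7, C8, C9, C10.
2. Last bond: C3=C4 (ring A) by ring-closing metathesis. Before it: O–C5 (ring B) together with C4–C15 by alkoxycarbonylative cyclisation of a C5 allene with the tertiary C10–OH. The C8 ester comes from acylation with the (2S,3R)-epoxy acid.
3. Key disconnection: C7–C11 of the γ-lactone. The enabling feature is that C7 lies between the two oxygen-bearing carbons C6 (lactone O) and C8 (acyloxy O), so the target hides a 2,3-epoxy alcohol. A phosphonoacetate carbanion held on O6 opens a trans C7–C8 epoxide 5-exo at C7, the epoxide oxygen becomes O8, and the phosphonate then delivers C13 in the same flask.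
4. The erythro epoxy alcohol comes from an (E)-enynol by matched Sharpless epoxidation; C6 from catalytic alkynylation of an enal; C10 from geraniol (Sharpless epoxidation, reductive opening).
5. Ring order: γ-lactone, then ring B (oxepane), then ring A (oxepene).

Key step: step 9

Remark on the chemistry: the side chain is read as (2S,3R)-2,3-dimethyloxirane-2-carboxylate (methyl groups cis, i.e. the epoxide of an (E)-2-methylbut-2-enoate); the tertiary C10 hydroxyl is carried unprotected throughout.

**Route**

Step 1
Reactants: 1 geraniol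
Product: 2 (2S,3S)-2,3-epoxygeraniol
Conditions: Ti(OiPr)4 (5 mol %), L-(+)-diisopropyl tartrate (7 mol %), tBuOOH, 4 Å MS, CH2Cl2, −20 °C
Reagents that add atoms: tert-butyl hydroperoxide, CC(C)(C)OO
Why: Sharpless asymmetric epoxidation of the primary allylic alcohol, in which the L-(+)-tartrate–titanium complex delivers oxygen to the face that gives the (2S,3S)-epoxide and so fixes the future C10 stereocentre.

Step 2
Reactants: 2 (2S,3S)-2,3-epoxygeraniol
Product: 3 (3S)-3,7-dimethyloct-6-ene-1,3-diol
Conditions: NaAlH2(OCH2CH2OMe)2, THF, 0 °C; aq. Rochelle salt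
Reagents that add atoms: none
Why: The alkoxyaluminate formed at the C1 hydroxyl delivers hydride intramolecularly to C2 (regioselective reductive opening of a 2,3-epoxy alcohol), so the tertiary C–O bond and its configuration are kept.

Step 3
Reactants: 3 (3S)-3,7-dimethyloct-6-ene-1,3-diol; 4 (triphenylphosphoranylidene)acetaldehyde
Product: 6 (2E,5S)-5-hydroxy-5,9-dimethyldeca-2,8-dienal, via β-hydroxy aldehyde 5 (not isolated)
Conditions: TEMPO (10 mol %), PhI(OAc)2 (1.1 equiv), CH2Cl2, 23 °C; then 4 (1.2 equiv), 40 °C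
Reagents that add atoms: none
Why: Oxoammonium oxidation is selective for the primary alcohol, and the aldehyde is trapped in the same flask by a Wittig reaction with the stabilised formyl ylide, which should give the (E)-enal without isolating the dehydration-prone β-hydroxy aldehyde.

Step 4
Reactants: 6 (2E,5S)-5-hydroxy-5,9-dimethyldeca-2,8-dienal; 7 tert-butyldimethyl(prop-2-yn-1-yloxy)silane
Product: 8 (4S,5E,8S)-1-[(tert-butyldimethylsilyl)oxy]-8,12-dimethyltrideca-5,11-dien-2-yne-4,8-diol
Conditions: ProPhenol ligand (20 mol %; antipode chosen for Re-face addition, (R,R) expected), Ph3P=O (40 mol %), ZnMe2 (4 equiv), 7 (3 equiv), toluene, 4 °C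
Reagents that add atoms: none
Why: Dinuclear zinc–ProPhenol catalysed enantioselective alkynylation of the enal, in which the ligand directs the alkynylzinc to the Re face of the aldehyde and sets the carbinol carbon (C6 of the skeleton) as 4S, while excess ZnMe2 absorbs the tertiary hydroxyl.

Step 5
Reactants: 8 (4S,5E,8S)-1-[(tert-butyldimethylsilyl)oxy]-8,12-dimethyltrideca-5,11-dien-2-yne-4,8-diol
Product: 9 (1R)-4-[(tert-butyldimethylsilyl)oxy]-1-{(2R,3R)-3-[(2S)-2-hydroxy-2,6-dimethylhept-5-en-1-yl]oxiran-2-yl}but-2-yn-1-ol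
Conditions: Ti(OiPr)4 (1.0 equiv), D-(−)-diisopropyl tartrate (1.2 equiv), tBuOOH (2 equiv), 4 Å MS, CH2Cl2, −20 °C
Reagents that add atoms: tert-butyl hydroperoxide, CC(C)(C)OO
Why: Sharpless asymmetric epoxidation of a secondary (E)-allylic alcohol in its matched pairing, so the (4S)-carbinol should react fast with the D-(−)-tartrate catalyst and give the erythro epoxy alcohol with C8 as in the target and C7 ready for inversion, the alkyne and the remote trisubstituted alkene being inert and any (4R)-epimer being left behind.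

Step 6
Reactants: 9 (1R)-4-[(tert-butyldimethylsilyl)oxy]-1-{(2R,3R)-3-[(2S)-2-hydroxy-2,6-dimethylhept-5-en-1-yl]oxiran-2-yl}but-2-yn-1-ol; 10 2-(diethoxyphosphoryl)acetic acid
Product: 11 (1R)-4-[(tert-butyldimethylsilyl)oxy]-1-{(2S,3R)-3-[(2S)-2-hydroxy-2,6-dimethylhept-5-en-1-yl]oxiran-2-yl}but-2-yn-1-yl 2-(diethoxyphosphoryl)acetate
Conditions: N,N'-dicyclohexylcarbodiimide, DMAP (10 mol %), CH2Cl2, 0 → 23 °C
Reagents that add atoms: none
Why: Steglich esterification acylates the secondary epoxy carbinol and leaves the tertiary alcohol untouched, which places the phosphonate-stabilised carbon nucleophile on O6 without touching a stereocentre (the descriptor at the oxirane carbon changes only through substituent priority).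

Step 7
Reactants: 11 (1R)-4-[(tert-butyldimethylsilyl)oxy]-1-{(2S,3R)-3-[(2S)-2-hydroxy-2,6-dimethylhept-5-en-1-yl]oxiran-2-yl}but-2-yn-1-yl 2-(diethoxyphosphoryl)acetate
Product: 12 (1R)-4-hydroxy-1-{(2S,3R)-3-[(2S)-2-hydroxy-2,6-dimethylhept-5-en-1-yl]oxiran-2-yl}but-2-yn-1-yl 2-(diethoxyphosphoryl)acetate
Conditions: HF·pyridine, pyridine, THF, 0 °C
Reagents that add atoms: none
Why: Desilylation by buffered hydrogen fluoride frees the primary propargylic alcohol and avoids basic fluoride, which would deprotonate the phosphonoacetate prematurely.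

Step 8
Reactants: 12 (1R)-4-hydroxy-1-{(2S,3R)-3-[(2S)-2-hydroxy-2,6-dimethylhept-5-en-1-yl]oxiran-2-yl}but-2-yn-1-yl 2-(diethoxyphosphoryl)acetate
Product: 15 (1R)-1-{(2S,3R)-3-[(2S)-2-hydroxy-2,6-dimethylhept-5-en-1-yl]oxiran-2-yl}buta-2,3-dien-1-yl 2-(diethoxyphosphoryl)acetate, via N-alkyl sulfonylhydrazine 13 (not isolated), via propargyl diazene 14 (not isolated)
Conditions: PPh3, diethyl azodicarboxylate, 2-nitrobenzenesulfonylhydrazide, THF, −15 °C; then 23 °C
Reagents that add atoms: none
Why: Myers allene synthesis, in which Mitsunobu N-alkylation at the only competent (primary propargylic) hydroxyl, loss of sulfinic acid and retro-ene loss of N2 from the propargyl diazene transpose the alkyne into the terminal allene at C5 under conditions too mild to touch the epoxide or the phosphonoacetate.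

Step 9
Reactants: 15 (1R)-1-{(2S,3R)-3-[(2S)-2-hydroxy-2,6-dimethylhept-5-en-1-yl]oxiran-2-yl}buta-2,3-dien-1-yl 2-(diethoxyphosphoryl)acetate
Product: 17 (4R,5R)-4-[(1R,3S)-1,3-dihydroxy-3,7-dimethyloct-6-en-1-yl]-3-methylidene-5-(propa-1,2-dien-1-yl)oxolan-2-one, via α-phosphono lactone 16 (not isolated)
Conditions: NaH (1.1 equiv), THF, 0 → 45 °C; then (CH2O)n, 23 °C; aq. NH4Cl
Reagents that add atoms: formaldehyde (from paraformaldehyde), C=O
Why: Proposed new method: the sodium enolate of the phosphonoacetate, held on O6, attacks C7 of the trans C7–C8 epoxide anti to the epoxide oxygen in a 5-exo-tet closure that forms the C7–C11 bond of the γ-lactone ring (C11–C12–O–C6–C7); the closest known reaction type is the intermolecular opening of epoxides by phosphonoacetate anions followed by Horner–Wadsworth–Emmons methylenation, and the 5-exo openings of 2,3-epoxy alcohol carbamates and the Stork epoxynitrile cyclisation show that a short tether on the carbinol oxygen reaches the proximal epoxide carbon. C7 is set by SN2 inversion and C8 keeps the epoxide configuration, so the erythro epoxy ester derived from the (E)-alkene should give the trans-4,5-disubstituted lactone with O8 and C11 in the relative arrangement of the target, i.e. the whole C6/C7/C8 triad. The C8 alkoxide is quenched by proton transfer from the more acidic C11–H, so the resting species is the phosphonate-stabilised lactone enolate of 16, which condenses with formaldehyde (Horner–Wadsworth–Emmons) to give the exocyclic C11=C13 alkene; the C11 stereocentre of 16 is therefore irrelevant. The step needs 5-exo attack at C7 rather than 6-endo attack at C8, which the collinear SN2 geometry allowed by the three-atom O–C(=O)–C tether should secure, and C-alkylation through the s-cis ester rotamer, which the sodium ion bridging enolate and epoxide oxygen should favour. One equivalent of base leaves the tertiary C10 hydroxyl protonated, and the allene and the trisubstituted alkene are inert to the carbanion.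

Step 10
Reactants: 18 (2E)-2-methylbut-2-en-1-ol
Product: 19 [(2R,3R)-2,3-dimethyloxiran-2-yl]methanol
Conditions: Ti(OiPr)4 (5 mol %), D-(−)-diethyl tartrate (7 mol %), tBuOOH, 4 Å MS, CH2Cl2, −20 °C
Reagents that add atoms: tert-butyl hydroperoxide, CC(C)(C)OO
Why: Sharpless asymmetric epoxidation of the trisubstituted primary allylic alcohol with the D-(−)-tartrate catalyst sets both side-chain stereocentres by reagent control.

Step 11
Reactants: 19 [(2R,3R)-2,3-dimethyloxiran-2-yl]methanol
Product: 20 (2S,3R)-2,3-dimethyloxirane-2-carboxylic acid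
Conditions: TEMPO (20 mol %), PhI(OAc)2 (2.2 equiv), MeCN/H2O 1:1, 23 °C
Reagents that add atoms: water, O
Why: Oxoammonium oxidation through the aldehyde hydrate converts the primary alcohol into the acid, the quaternary α-carbon cannot epimerise, and the descriptor change to 2S reflects only substituent priority.

Step 12
Reactants: 17 (4R,5R)-4-[(1R,3S)-1,3-dihydroxy-3,7-dimethyloct-6-en-1-yl]-3-methylidene-5-(propa-1,2-dien-1-yl)oxolan-2-one; 20 (2S,3R)-2,3-dimethyloxirane-2-carboxylic acid
Product: 21 (1R,3S)-3-hydroxy-3,7-dimethyl-1-[(2R,3R)-4-methylidene-5-oxo-2-(propa-1,2-dien-1-yl)oxolan-3-yl]oct-6-en-1-yl (2S,3R)-2,3-dimethyloxirane-2-carboxylate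
Conditions: 20, 2,4,6-Cl3C6H2COCl, Et3N, THF, 23 °C; then 17, DMAP, toluene, 23 °C
Reagents that add atoms: none
Why: Yamaguchi esterification through the mixed anhydride and DMAP acylates the secondary C8 hydroxyl with retention (the tertiary one is inert) and blocks O8 from competing as a nucleophile in the next step.

Step 13
Reactants: 21 (1R,3S)-3-hydroxy-3,7-dimethyl-1-[(2R,3R)-4-methylidene-5-oxo-2-(propa-1,2-dien-1-yl)oxolan-3-yl]oct-6-en-1-yl (2S,3R)-2,3-dimethyloxirane-2-carboxylate
Product: 22 ring-B oxepane acrylate: methyl 2-substituted prop-2-enoate on C5 of the (5R,6S,7R,8R,10S)-oxepane trans-fused to the α-methylene-γ-lactone (skeleton numbering)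
Conditions: Pd(OCOCF3)2 (10 mol %), p-benzoquinone (2 equiv), CO (1 atm), MeOH (5 equiv), CH2Cl2, 0 → 23 °C
Reagents that add atoms: carbon monoxide, [C-]#[O+]; methanol, CO
Why: Intramolecular alkoxypalladation–methoxycarbonylation of the hydroxy-allene, in which divalent palladium activates the allene, the tertiary C10 hydroxyl attacks the substituted terminus C5 anti to the metal (7-exo, closing ring B), the vinylpalladium at C4 inserts CO and is cleaved by methanol while benzoquinone reoxidises zerovalent palladium; C5 should form with the acrylate arm trans to the C6–O bond and cis to the C10 side chain, the only arrangement that can be bridged afterwards.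

Step 14
Reactants: 22 ring-B oxepane acrylate
Product: 23 CNP0240298.1
Conditions: second-generation Grubbs catalyst RuCl2(H2IMes)(PCy3)(=CHPh) (10 mol %), toluene (2 mM), 80 °C
Reagents that add atoms: none
Why: Ring-closing metathesis between the 1,1-disubstituted acrylate olefin and the isobutenyl terminus (loss of 2-methylpropene) closes ring A as the trisubstituted enoate, whose geometry is fixed by the seven-membered ring, while the electron-poor α-methylene lactone stays a spectator; closures of 2,7-cis-dialkenyl cyclic ethers to oxa-bridged bicycles are a well-used reaction type.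

**Compound list**
1 | geraniol, (2E)-3,7-dimethylocta-2,6-dien-1-ol | OC/C=C(C)/CCC=C(C)C | starting material
2 | (2S,3S)-2,3-epoxygeraniol | OC[C@@H]1O[C@@]1(C)CCC=C(C)C | intermediate
3 | (3S)-3,7-dimethyloct-6-ene-1,3-diol | OCC[C@@](C)(O)CCC=C(C)C | intermediate
4 | (triphenylphosphoranylidene)acetaldehyde | O=CC=P(c1ccccc1)(c1ccccc1)c1ccccc1 | starting material
5 | (3S)-3-hydroxy-3,7-dimethyloct-6-enal (not isolated) | O=CC[C@@](C)(O)CCC=C(C)C | intermediate
6 | (2E,5S)-5-hydroxy-5,9-dimethyldeca-2,8-dienal | O=C/C=C/C[C@@](C)(O)CCC=C(C)C | intermediate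
7 | tert-butyldimethyl(prop-2-yn-1-yloxy)silane | C#CCO[Si](C)(C)C(C)(C)C | starting material
8 | (4S,5E,8S)-1-[(tert-butyldimethylsilyl)oxy]-8,12-dimethyltrideca-5,11-dien-2-yne-4,8-diol | CC(C)(C)[Si](C)(C)OCC#C[C@@H](O)/C=C/C[C@@](C)(O)CCC=C(C)C | intermediate
9 | (1R)-4-[(tert-butyldimethylsilyl)oxy]-1-{(2R,3R)-3-[(2S)-2-hydroxy-2,6-dimethylhept-5-en-1-yl]oxiran-2-yl}but-2-yn-1-ol | CC(C)(C)[Si](C)(C)OCC#C[C@@H](O)[C@H]1O[C@@H]1C[C@@](C)(O)CCC=C(C)C | intermediate
10 | 2-(diethoxyphosphoryl)acetic acid | CCOP(=O)(CC(=O)O)OCC | starting material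
11 | 2-(diethoxyphosphoryl)acetate of 9 | CC(C)(C)[Si](C)(C)OCC#C[C@@H](OC(=O)CP(=O)(OCC)OCC)[C@H]1O[C@@H]1C[C@@](C)(O)CCC=C(C)C | intermediate
12 | (1R)-4-hydroxy-1-{(2S,3R)-3-[(2S)-2-hydroxy-2,6-dimethylhept-5-en-1-yl]oxiran-2-yl}but-2-yn-1-yl 2-(diethoxyphosphoryl)acetate | OCC#C[C@@H](OC(=O)CP(=O)(OCC)OCC)[C@H]1O[C@@H]1C[C@@](C)(O)CCC=C(C)C | intermediate
13 | N-alkyl-N-(2-nitrobenzenesulfonyl)hydrazine from 12 (not isolated) | NN(CC#C[C@@H](OC(=O)CP(=O)(OCC)OCC)[C@H]1O[C@@H]1C[C@@](C)(O)CCC=C(C)C)S(=O)(=O)c1ccccc1[N+](=O)[O-] | intermediate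
14 | propargyl diazene (not isolated) | N=NCC#C[C@@H](OC(=O)CP(=O)(OCC)OCC)[C@H]1O[C@@H]1C[C@@](C)(O)CCC=C(C)C | intermediate
15 | (1R)-1-{(2S,3R)-3-[(2S)-2-hydroxy-2,6-dimethylhept-5-en-1-yl]oxiran-2-yl}buta-2,3-dien-1-yl 2-(diethoxyphosphoryl)acetate | C=C=C[C@@H](OC(=O)CP(=O)(OCC)OCC)[C@H]1O[C@@H]1C[C@@](C)(O)CCC=C(C)C | intermediate
16 | (4R,5R)-3-(diethoxyphosphoryl)-4-[(1R,3S)-1,3-dihydroxy-3,7-dimethyloct-6-en-1-yl]-5-(propa-1,2-dien-1-yl)oxolan-2-one, C3 epimers (not isolated) | CCOP(=O)(OCC)C1C(=O)O[C@H](C=C=C)[C@H]1[C@H](O)C[C@@](C)(O)CCC=C(C)C | intermediate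
17 | (4R,5R)-4-[(1R,3S)-1,3-dihydroxy-3,7-dimethyloct-6-en-1-yl]-3-methylidene-5-(propa-1,2-dien-1-yl)oxolan-2-one | C=C1C(=O)O[C@H](C=C=C)[C@H]1[C@H](O)C[C@@](C)(O)CCC=C(C)C | intermediate
18 | (2E)-2-methylbut-2-en-1-ol | C/C=C(\C)CO | starting material
19 | [(2R,3R)-2,3-dimethyloxiran-2-yl]methanol | OC[C@@]1(C)O[C@@H]1C | intermediate
20 | (2S,3R)-2,3-dimethyloxirane-2-carboxylic acid | OC(=O)[C@@]1(C)O[C@@H]1C | intermediate
21 | (1R,3S)-3-hydroxy-3,7-dimethyl-1-[(2R,3R)-4-methylidene-5-oxo-2-(propa-1,2-dien-1-yl)oxolan-3-yl]oct-6-en-1-yl (2S,3R)-2,3-dimethyloxirane-2-carboxylate | C=C1C(=O)O[C@H](C=C=C)[C@H]1[C@H](OC(=O)[C@@]1(C)O[C@@H]1C)C[C@@](C)(O)CCC=C(C)C | intermediate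
22 | ring-B oxepane acrylate, (5R,6S,7R,8R,10S) in skeleton numbering | C=C1C(=O)O[C@H]2[C@H]1[C@H](OC(=O)[C@@]1(C)O[C@@H]1C)C[C@](C)(CCC=C(C)C)O[C@@H]2C(=C)C(=O)OC | intermediate
23 | CNP0240298.1 | C=C1C(=O)O[C@H]2[C@H]1[C@H](OC(=O)[C@@]1(C)O[C@@H]1C)C[C@]1(C)CCC=C(C(=O)OC)[C@H]2O1 | target

**Count and risks**

Total step count: 14 (12 in the main line, 2 for the side-chain acid). Longest linear sequence: 12 steps (steps 1–9 and 12–14).

Steps most likely to fail:

1. Step 9 (bears the label). The ester may stay in its s-trans rotamer so that the carbanion never reaches C7 and intermolecular alkylation takes over. Attack may go 6-endo at C8 to a δ-lactone. The C8 alkoxide may take over the phosphoryl group and close a cyclopropane, or the lactone acyl group may migrate to O8. The fallback uses known reaction types and makes the same C7–C11 ring closure by a radical instead of an anion; it sets out from 9 and comes back at 21. O-Alkylation of the C6 hydroxyl of 9 with propargyl bromide (Ag2O, CH2Cl2) should give the prop-2-ynyl ether F1. Trivalent titanium (Cp2TiCl from Cp2TiCl2 and Zn, THF, 23 °C) opens the epoxide by homolysis of the C7–O bond, and the β-titanoxy C7 radical closes 5-exo-dig on the ether alkyne to the 3-methylideneoxolane F2, with the C8–O bond untouched and the trans ring substitution that such closures usually give. Yamaguchi esterification with 20 should give the C8 ester F3. Allylic oxidation of the ring O–CH2 group with hexavalent chromium (CrO3·2C5H5N, CH2Cl2) should give the α-methylene lactone F4. HF·pyridine should free the propargylic alcohol F5, and the conditions of step 8 convert it into 21.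

2. Step 13. External methanol may capture the palladium–allene complex faster than the hindered tertiary hydroxyl closes a seven-membered ring. Attack on the wrong allene face would give the 5,10-trans ether that cannot be bridged. The same hydroxyl may cyclise 5-exo onto the trisubstituted alkene. The fallback separates C–O from C–C(O) bond formation and removes the alcohol from the cyclisation; it sets out from 21 and comes back at 22. Under Pd(OAc)2 (cat.), LiBr, Cu(OAc)2, K2CO3 and O2 in MeCN, bromopalladation of the allene gives a 2-bromo-π-allylpalladium that the tertiary hydroxyl attacks at C5, which should give the ring-B vinyl bromide F6. Methoxycarbonylation of F6 (PdCl2(PPh3)2, CO 1 atm, MeOH, Et3N, DMF, 50 °C) then gives 22.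

3. Step 4. The zinc alkoxide of the tertiary alcohol may enter the dinuclear zinc catalyst and erode turnover or facial selectivity, and the alkynylzinc may add in conjugate fashion. The fallback gives up catalytic control at C6 and lets the next step sort the epimers; it sets out from 6 and comes back at 9. The lithium acetylide of 7 (n-BuLi, THF, −78 °C; two equivalents, one consumed by the tertiary hydroxyl) adds without facial control to give the C4-epimeric enynol mixture F7. Under the conditions of step 5 only the matched (4S)-epimer should be epoxidised, giving 9, while the unreacted (4R)-alcohol is separated.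

**Further compounds**
F1 | step 9 | prop-2-yn-1-yl ether of 9 at the C6 oxygen | CC(C)(C)[Si](C)(C)OCC#C[C@@H](OCC#C)[C@H]1O[C@@H]1C[C@@](C)(O)CCC=C(C)C
F2 | step 9 | 3-methylideneoxolane from the radical closure, C8 hydroxyl free | C=C1CO[C@H](C#CCO[Si](C)(C)C(C)(C)C)[C@H]1[C@H](O)C[C@@](C)(O)CCC=C(C)C
F3 | step 9 | C8 (2S,3R)-2,3-dimethyloxirane-2-carboxylate of F2 | C=C1CO[C@H](C#CCO[Si](C)(C)C(C)(C)C)[C@H]1[C@H](OC(=O)[C@@]1(C)O[C@@H]1C)C[C@@](C)(O)CCC=C(C)C
F4 | step 9 | α-methylene-γ-lactone from allylic oxidation of F3 | C=C1C(=O)O[C@H](C#CCO[Si](C)(C)C(C)(C)C)[C@H]1[C@H](OC(=O)[C@@]1(C)O[C@@H]1C)C[C@@](C)(O)CCC=C(C)C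
F5 | step 9 | primary propargylic alcohol from desilylation of F4 | C=C1C(=O)O[C@H](C#CCO)[C@H]1[C@H](OC(=O)[C@@]1(C)O[C@@H]1C)C[C@@](C)(O)CCC=C(C)C
F6 | step 13 | ring-B vinyl bromide (C4–Br in place of the ester carbon of 22) | C=C1C(=O)O[C@H]2[C@H]1[C@H](OC(=O)[C@@]1(C)O[C@@H]1C)C[C@](C)(CCC=C(C)C)O[C@@H]2C(Br)=C
F7 | step 4 | C4-epimeric mixture of enynol 8 | CC(C)(C)[Si](C)(C)OCC#CC(O)/C=C/C[C@@](C)(O)CCC=C(C)C
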